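**Retrosynthetic overview**
- Target ⇒ its 4'-O-benzyl ether ⇒ last C–C bond C4(flavan)–C8(flavanone): a C4 cation released from a 4-phenylthioflavan is trapped by natural (2S)-pinocembrin, which sets 4R (trans to the 2-aryl group).
- 4-Phenylthioflavan ⇒ pyran ring closed at O1–C2 by Mitsunobu inversion of a (3R)-benzylic carbinol.
- Key C3–C4 bond: the carbon that later becomes the C4 cation is first used as a sulfur-stabilised benzylic carbanion (umpolung, d1 synthon) that opens (S)-4-benzyloxystyrene oxide; the C2 configuration comes in with the epoxide.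
- Sulfide ⇐ 2-hydroxy-4,6-dimethoxybenzaldehyde + PhSH; epoxide ⇐ 4'-benzyloxyphenacyl bromide by CBS reduction.
- Ring order: the benzene rings and the whole flavanone are purchased; the only ring made is the flavan pyran ring (step 4); the two flavonoid halves are joined afterwards (step 5).

Assumption: (2S)-pinocembrin is bought as the natural enantiomer; C4 of the flavan is carried as an epimer mixture through steps 3 and 4 because it is ionised in step 5.

**Step 1**
Reactants: 1 2-hydroxy-4,6-dimethoxybenzaldehyde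
Product: 3 3,5-dimethoxy-2-[(phenylsulfanyl)methyl]phenol, via benzylic alcohol 2 (not isolated)
Conditions: NaBH4, MeOH/THF, 0 °C; then PhSH (5 equiv), AcOH, 40 °C
Reagents that add atoms: thiophenol, Sc1ccccc1
Why: Borohydride reduction gives the o-hydroxybenzylic alcohol, whose hydroxyl is then replaced by the thiol in an acid-promoted SN1-type thioetherification assisted by the ortho-hydroxyl and the two methoxy groups; no stereocentre is formed.

**Step 2**
Reactants: 4 1-[4-(benzyloxy)phenyl]-2-bromoethan-1-one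
Product: 6 (2S)-2-[4-(benzyloxy)phenyl]oxirane, via (1S)-bromohydrin 5 (not isolated)
Conditions: (S)-Me-CBS (10 mol %), BH3·SMe2, THF, 0 °C; MeOH; then 2 M NaOH, rt
Reagents that add atoms: none
Why: Corey–Bakshi–Shibata reduction delivers hydride to the ketone face that gives the (S)-bromohydrin (aryl large, CH2Br small), and hydroxide then closes the epoxide by intramolecular Williamson displacement at CH2 without touching the stereocentre.

**Step 3**
Reactants: 3 3,5-dimethoxy-2-[(phenylsulfanyl)methyl]phenol; 6 (2S)-2-[4-(benzyloxy)phenyl]oxirane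
Product: 8 2-[(1RS,3R)-3-[4-(benzyloxy)phenyl]-3-hydroxy-1-(phenylsulfanyl)propyl]-3,5-dimethoxyphenol, via dilithiated sulfide dianion 7 (not isolated)
Conditions: n-BuLi (2.1 equiv), TMEDA, THF, −78 → −20 °C; then 6, −78 °C → rt; aq NH4Cl
Reagents that add atoms: none
Why: Proposed new method: two equivalents of n-BuLi give the phenoxide and then, by chelation-assisted lateral lithiation, the sulfur-stabilised benzylic carbanion, so that the carbon which later serves as the C4 cation acts here as a nucleophile (Corey–Seebach-type umpolung) and attacks the unhindered CH2 of the epoxide by SN2, carrying the epoxide stereocentre over unchanged as the (3R)-carbinol while C1 forms as an inconsequential epimer mixture; the closest known reactions are epoxide openings by α-lithiobenzyl phenyl sulfides and by dianions of 2-(2-hydroxyaryl)-1,3-dithianes.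

**Step 4**
Reactants: 8 2-[(1RS,3R)-3-[4-(benzyloxy)phenyl]-3-hydroxy-1-(phenylsulfanyl)propyl]-3,5-dimethoxyphenol
Product: 9 (2S,4RS)-2-[4-(benzyloxy)phenyl]-5,7-dimethoxy-4-(phenylsulfanyl)-3,4-dihydro-2H-chromene
Conditions: PPh3, DIAD, THF, 0 °C → rt
Reagents that add atoms: none
Why: Intramolecular Mitsunobu etherification, in which the phenol displaces the phosphine-activated benzylic hydroxyl by SN2 with inversion, turns the (3R)-carbinol into the (2S)-flavan centre and closes the pyran ring.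

**Step 5**
Reactants: 9 (2S,4RS)-2-[4-(benzyloxy)phenyl]-5,7-dimethoxy-4-(phenylsulfanyl)-3,4-dihydro-2H-chromene; 10 (2S)-pinocembrin
Product: 12 (2S)-8-{(2S,4R)-2-[4-(benzyloxy)phenyl]-5,7-dimethoxy-3,4-dihydro-2H-chromen-4-yl}-5,7-dihydroxy-2-phenyl-2,3-dihydro-4H-chromen-4-one, via flavan-4-yl cation triflate 11 (not isolated)
Conditions: AgOTf (1.2 equiv), 10 (3 equiv), 4 Å MS, THF, −40 → 0 °C, 9 added slowly
Reagents that add atoms: none
Why: Monovalent silver abstracts the thiolate to give the 5,7-dimethoxy-stabilised C4 benzylic cation, which is captured in a Friedel–Crafts alkylation by C8 of pinocembrin (C6 is crowded by the chelated 5-OH) through pseudo-axial attack anti to the equatorial 2-aryl group, so the 2,4-trans (4R) centre is set by substrate control and both C4 epimers of 9 converge.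

**Step 6**
Reactants: 12 (2S)-8-{(2S,4R)-2-[4-(benzyloxy)phenyl]-5,7-dimethoxy-3,4-dihydro-2H-chromen-4-yl}-5,7-dihydroxy-2-phenyl-2,3-dihydro-4H-chromen-4-one
Product: 13 (2S)-8-[(2S,4R)-2-(4-hydroxyphenyl)-5,7-dimethoxy-3,4-dihydro-2H-chromen-4-yl]-5,7-dihydroxy-2-phenyl-2,3-dihydro-4H-chromen-4-one
Conditions: H2 (1 atm), Pd/C, EtOAc/MeOH, rt
Reagents that add atoms: none
Why: Hydrogenolysis of the aryl benzyl ether over palladium on carbon frees the 4'-phenol, while the flavanone carbonyl, the cyclic benzylic ethers and all three stereocentres are untouched at one atmosphere.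

**Compound list**
1 | 2-hydroxy-4,6-dimethoxybenzaldehyde | COc1cc(O)c(C=O)c(OC)c1 | starting material
2 | 2-(hydroxymethyl)-3,5-dimethoxyphenol | COc1cc(O)c(CO)c(OC)c1 | intermediate
3 | 3,5-dimethoxy-2-[(phenylsulfanyl)methyl]phenol | COc1cc(O)c(CSc2ccccc2)c(OC)c1 | intermediate
4 | 1-[4-(benzyloxy)phenyl]-2-bromoethan-1-one | O=C(CBr)c1ccc(OCc2ccccc2)cc1 | starting material
5 | (1S)-1-[4-(benzyloxy)phenyl]-2-bromoethan-1-ol | BrC[C@@H](O)c1ccc(OCc2ccccc2)cc1 | intermediate
6 | (2S)-2-[4-(benzyloxy)phenyl]oxirane | C1[C@@H](O1)c1ccc(OCc2ccccc2)cc1 | intermediate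
7 | lithium 2-[lithio(phenylsulfanyl)methyl]-3,5-dimethoxyphenolate (O,C-dianion of 3) | [Li+].[Li+].COc1cc([O-])c([CH-]Sc2ccccc2)c(OC)c1 | intermediate
8 | 2-[(1RS,3R)-3-[4-(benzyloxy)phenyl]-3-hydroxy-1-(phenylsulfanyl)propyl]-3,5-dimethoxyphenol (C1 epimers) | COc1cc(O)c(C(Sc2ccccc2)C[C@@H](O)c2ccc(OCc3ccccc3)cc2)c(OC)c1 | intermediate
9 | (2S,4RS)-2-[4-(benzyloxy)phenyl]-5,7-dimethoxy-4-(phenylsulfanyl)-3,4-dihydro-2H-chromene (C4 epimers) | COc1cc(OC)c2c(c1)O[C@H](c1ccc(OCc3ccccc3)cc1)CC2Sc1ccccc1 | intermediate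
10 | (2S)-pinocembrin, (2S)-5,7-dihydroxy-2-phenyl-2,3-dihydro-4H-chromen-4-one | Oc1cc(O)c2c(c1)O[C@H](c1ccccc1)CC2=O | starting material
11 | (2S)-2-[4-(benzyloxy)phenyl]-5,7-dimethoxy-3,4-dihydro-2H-chromen-4-ylium trifluoromethanesulfonate | COc1cc(OC)c2c(c1)O[C@H](c1ccc(OCc3ccccc3)cc1)C[CH+]2.[O-]S(=O)(=O)C(F)(F)F | intermediate
12 | (2S)-8-{(2S,4R)-2-[4-(benzyloxy)phenyl]-5,7-dimethoxy-3,4-dihydro-2H-chromen-4-yl}-5,7-dihydroxy-2-phenyl-2,3-dihydro-4H-chromen-4-one | COc1cc(OC)c2c(c1)O[C@H](c1ccc(OCc3ccccc3)cc1)C[C@H]2c1c(O)cc(O)c2c1O[C@H](c1ccccc1)CC2=O | intermediate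
13 | (2S)-8-[(2S,4R)-2-(4-hydroxyphenyl)-5,7-dimethoxy-3,4-dihydro-2H-chromen-4-yl]-5,7-dihydroxy-2-phenyl-2,3-dihydro-4H-chromen-4-one (CNP0188217.1) | COc1cc(OC)c2c(c1)O[C@H](c1ccc(O)cc1)C[C@H]2c1c(O)cc(O)c2c1O[C@H](c1ccccc1)CC2=O | target

**Count**
Total steps: 6. Longest linear sequence: 5 (1 → 3 → 8 → 9 → 12 → 13).

**Steps most likely to fail and their fallbacks**

Step 3 is the riskiest. The phenoxide lowers the acidity of the benzylic CH2, ring lithiation between the methoxy groups can compete, and the p-alkoxystyrene oxide can open at the benzylic carbon or rearrange. The fallback sets out from 1 and uses the classical 1,3-dithiane acyl-anion equivalent, passing through the flavanone. Propane-1,3-dithiol and BF3·OEt2 convert 1 into 2-(1,3-dithian-2-yl)-3,5-dimethoxyphenol F1. Its dianion (2 equiv n-BuLi) opens 6 to give 2-{2-[(2R)-2-[4-(benzyloxy)phenyl]-2-hydroxyethyl]-1,3-dithian-2-yl}-3,5-dimethoxyphenol F2. Mitsunobu closure gives (2S)-2-[4-(benzyloxy)phenyl]-5,7-dimethoxyspiro[chromane-4,2'-[1,3]dithiane] F3. MeI and CaCO3 in aqueous MeCN unmask (2S)-2-[4-(benzyloxy)phenyl]-5,7-dimethoxy-2,3-dihydro-4H-chromen-4-one F4. NaBH4 reduces it to (2S,4S)-2-[4-(benzyloxy)phenyl]-5,7-dimethoxy-3,4-dihydro-2H-chromen-4-ol F5. F5 is ionised with BF3·OEt2 in the presence of 10 and comes back to the route at 12.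

Step 5 is the second risk. Pinocembrin can also react at C6, the cation can alkylate ring A of a second molecule of 9, and some 2,4-cis isomer is expected, so the yield of pure 12 may be low even with excess 10 and chromatographic separation. The fallback sets out from 10 and blocks C6. Benzyltrimethylammonium dichloroiodate with CaCO3 in CH2Cl2/MeOH gives (2S)-5,7-dihydroxy-6-iodo-2-phenyl-2,3-dihydro-4H-chromen-4-one F10, iodination being expected ortho to the chelated 5-OH. AgOTf-promoted coupling with 9 can then only occur at C8 and gives (2S)-8-{(2S,4R)-2-[4-(benzyloxy)phenyl]-5,7-dimethoxy-3,4-dihydro-2H-chromen-4-yl}-5,7-dihydroxy-6-iodo-2-phenyl-2,3-dihydro-4H-chromen-4-one F11. H2 over Pd/C with NaOAc removes iodine and benzyl in one operation and comes back to the route at 13.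

Step 4 is the third risk. The p-alkoxybenzylic carbinol can eliminate to the styrene or leak through an SN1 path, which would erode the C2 configuration. The fallback sets out from 4 and forms the aryl–oxygen bond instead, with retention at the carbinol carbon. (R)-Me-CBS reduction of 4 gives (1R)-1-[4-(benzyloxy)phenyl]-2-bromoethan-1-ol F6, and NaOH closes it to (2R)-2-[4-(benzyloxy)phenyl]oxirane F7. Dianion 7 opens F7 to 2-[(1RS,3S)-3-[4-(benzyloxy)phenyl]-3-hydroxy-1-(phenylsulfanyl)propyl]-3,5-dimethoxyphenol F8. PhNTf2 with K2CO3 sulfonylates only the phenol to give 2-[(1RS,3S)-3-[4-(benzyloxy)phenyl]-3-hydroxy-1-(phenylsulfanyl)propyl]-3,5-dimethoxyphenyl trifluoromethanesulfonate F9. Pd(OAc)2 with t-BuXPhos and Cs2CO3 in toluene closes the ring by intramolecular aryl C–O coupling, which leaves the carbinol centre untouched, and comes back to the route at 9.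

**Further compounds**
F1 | step 3 | 2-(1,3-dithian-2-yl)-3,5-dimethoxyphenol | COc1cc(O)c(C2SCCCS2)c(OC)c1
F2 | step 3 | 2-{2-[(2R)-2-[4-(benzyloxy)phenyl]-2-hydroxyethyl]-1,3-dithian-2-yl}-3,5-dimethoxyphenol | COc1cc(O)c(C2(C[C@@H](O)c3ccc(OCc4ccccc4)cc3)SCCCS2)c(OC)c1
F3 | step 3 | (2S)-2-[4-(benzyloxy)phenyl]-5,7-dimethoxyspiro[chromane-4,2'-[1,3]dithiane] | COc1cc(OC)c2c(c1)O[C@H](c1ccc(OCc3ccccc3)cc1)CC21SCCCS1
F4 | step 3 | (2S)-2-[4-(benzyloxy)phenyl]-5,7-dimethoxy-2,3-dihydro-4H-chromen-4-one | COc1cc(OC)c2c(c1)O[C@H](c1ccc(OCc3ccccc3)cc1)CC2=O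
F5 | step 3 | (2S,4S)-2-[4-(benzyloxy)phenyl]-5,7-dimethoxy-3,4-dihydro-2H-chromen-4-ol | COc1cc(OC)c2c(c1)O[C@H](c1ccc(OCc3ccccc3)cc1)C[C@@H]2O
F6 | step 4 | (1R)-1-[4-(benzyloxy)phenyl]-2-bromoethan-1-ol | BrC[C@H](O)c1ccc(OCc2ccccc2)cc1
F7 | step 4 | (2R)-2-[4-(benzyloxy)phenyl]oxirane | C1[C@H](O1)c1ccc(OCc2ccccc2)cc1
F8 | step 4 | 2-[(1RS,3S)-3-[4-(benzyloxy)phenyl]-3-hydroxy-1-(phenylsulfanyl)propyl]-3,5-dimethoxyphenol | COc1cc(O)c(C(Sc2ccccc2)C[C@H](O)c2ccc(OCc3ccccc3)cc2)c(OC)c1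
F9 | step 4 | 2-[(1RS,3S)-3-[4-(benzyloxy)phenyl]-3-hydroxy-1-(phenylsulfanyl)propyl]-3,5-dimethoxyphenyl trifluoromethanesulfonate | COc1cc(OS(=O)(=O)C(F)(F)F)c(C(Sc2ccccc2)C[C@H](O)c2ccc(OCc3ccccc3)cc2)c(OC)c1
F10 | step 5 | (2S)-5,7-dihydroxy-6-iodo-2-phenyl-2,3-dihydro-4H-chromen-4-one | Oc1c(I)c(O)c2c(c1)O[C@H](c1ccccc1)CC2=O
F11 | step 5 | (2S)-8-{(2S,4R)-2-[4-(benzyloxy)phenyl]-5,7-dimethoxy-3,4-dihydro-2H-chromen-4-yl}-5,7-dihydroxy-6-iodo-2-phenyl-2,3-dihydro-4H-chromen-4-one | COc1cc(OC)c2c(c1)O[C@H](c1ccc(OCc3ccccc3)cc1)C[C@H]2c1c(O)c(I)c(O)c2c1O[C@H](c1ccccc1)CC2=O
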